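**Plan**
- Retrosynthesis: the two ester C–O bonds and the C–CHO bond of the acrolein unit are cut first (formyl from iodide, iodide from boron). Next the C2–C3 bond of the dihydrofuran is cut together with the C–B bond, giving an ortho-formyl aryl allenyl ether. That ether goes back through its O-propargyl isomer and the aryl ketone to methyl 5-acetylsalicylate.
- Enabling feature: in the 2,3-dihydrobenzofuran ring, C2 (on ring oxygen O1) and C3 (on the ester oxygen) are adjacent oxygen-bearing carbons of like polarity, and C2 carries the 1,1-disubstituted alkene C(=CH2)CHO. This is the pattern left when a gamma-oxyallyl metal adds through its oxygen-bearing carbon to an aldehyde carbon that becomes C3.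
- Forward order: the benzene ring of the salicylate is kept and its three substituents are elaborated in one linear chain. The only new ring, the dihydrofuran, closes in step 7; boron is then exchanged for iodine, both acyl groups are attached, and the formyl carbon is added last from CO.
- Stereochemistry: the side-chain (S) carbinol comes from asymmetric transfer hydrogenation (step 2). C2 and C3 are set in step 7, cis by the tethered cyclic transition state and (2R,3R) by the chiral bisphosphine on copper. No later step breaks a bond at a stereocentre.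

Key step: step 7

Assumption: the sense of induction of (S,S)-Ph-BPE in this ring closure cannot be derived from intermolecular cases; it is written as the ligand that gives Si-face attack on the formyl group, and (R,R)-Ph-BPE is to be used instead if a first trial on 8 shows the opposite sense.

**Step 1**
Reactants: 1 methyl 5-acetyl-2-hydroxybenzoate; 2 3-bromoprop-1-yne
Product: 3 methyl 5-acetyl-2-(prop-2-yn-1-yloxy)benzoate
Conditions: K2CO3, DMF, 25 °C
Reagents that add atoms: none
Why: Williamson ether synthesis, in which the salicylate phenoxide formed by K2CO3 displaces bromide from the primary propargylic carbon (SN2) while the ketone and ester are untouched.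

**Step 2**
Reactants: 3 methyl 5-acetyl-2-(prop-2-yn-1-yloxy)benzoate
Product: 4 methyl 5-[(1S)-1-hydroxyethyl]-2-(prop-2-yn-1-yloxy)benzoate
Conditions: RuCl[(S,S)-TsDPEN](p-cymene) (1 mol %), HCO2H/Et3N (5:2), 30 °C
Reagents that add atoms: none
Why: Noyori asymmetric transfer hydrogenation of an aryl methyl ketone, in which the (S,S)-diamine ruthenium hydride gives the (S)-1-arylethanol by outer-sphere hydride and proton transfer that is selective for C=O over the ester and the alkyne.

**Step 3**
Reactants: 4 methyl 5-[(1S)-1-hydroxyethyl]-2-(prop-2-yn-1-yloxy)benzoate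
Product: 5 methyl 5-[(1S)-1-(tert-butyldimethylsilyloxy)ethyl]-2-(prop-2-yn-1-yloxy)benzoate
Conditions: TBSCl, imidazole, DMF, rt
Reagents that add atoms: tert-butyldimethylsilyl chloride, CC(C)(C)[Si](C)(C)Cl
Why: imidazole-promoted silylation of the secondary alcohol at oxygen, which leaves the carbinol configuration unchanged and protects this ionisable para-alkoxybenzylic position through the basic and hydridic steps that follow.

**Step 4**
Reactants: 5 methyl 5-[(1S)-1-(tert-butyldimethylsilyloxy)ethyl]-2-(prop-2-yn-1-yloxy)benzoate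
Product: 6 methyl 5-[(1S)-1-(tert-butyldimethylsilyloxy)ethyl]-2-(propa-1,2-dien-1-yloxy)benzoate
Conditions: KOt-Bu (0.3 equiv), THF, 0 °C to rt
Reagents that add atoms: none
Why: base-catalysed propargyl-to-allenyl isomerisation of an aryl propargyl ether (1,3-prototropic shift through the oxygen-stabilised anion), held at the allene by a sub-stoichiometric amount of base and run on the non-enolisable ester because a free formyl group would be attacked.

**Step 5**
Reactants: 6 methyl 5-[(1S)-1-(tert-butyldimethylsilyloxy)ethyl]-2-(propa-1,2-dien-1-yloxy)benzoate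
Product: 7 {5-[(1S)-1-(tert-butyldimethylsilyloxy)ethyl]-2-(propa-1,2-dien-1-yloxy)phenyl}methanol
Conditions: i-Bu2AlH (2.5 equiv), CH2Cl2, −78 to 0 °C; aq. potassium sodium tartrate
Reagents that add atoms: none
Why: complete reduction of the ester to the primary alcohol by the aluminium hydride, chosen over a partial reduction for reliability (any tert-butyl ester formed by exchange in step 4 converges here), with a neutral tartrate work-up that spares the acid-labile allenyl ether.

**Step 6**
Reactants: 7 {5-[(1S)-1-(tert-butyldimethylsilyloxy)ethyl]-2-(propa-1,2-dien-1-yloxy)phenyl}methanol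
Product: 8 5-[(1S)-1-(tert-butyldimethylsilyloxy)ethyl]-2-(propa-1,2-dien-1-yloxy)benzaldehyde
Conditions: MnO2, CH2Cl2, rt
Reagents that add atoms: none
Why: MnO2 oxidation of a benzylic alcohol, which stops at the aldehyde under neutral heterogeneous conditions that leave the allenyl and silyl ethers intact.

**Step 7**
Reactants: 8 5-[(1S)-1-(tert-butyldimethylsilyloxy)ethyl]-2-(propa-1,2-dien-1-yloxy)benzaldehyde; 9 bis(pinacolato)diboron
Product: 11 (2R,3R)-5-[(1S)-1-(tert-butyldimethylsilyloxy)ethyl]-2-[1-(4,4,5,5-tetramethyl-1,3,2-dioxaborolan-2-yl)ethenyl]-2,3-dihydro-1-benzofuran-3-ol, via O-pinacolboryl ether 10 (not isolated)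
Conditions: CuCl (5 mol %), (S,S)-Ph-BPE (6 mol %), NaOt-Bu (20 mol %), THF, 0 °C to rt; aq. NH4Cl work-up
Reagents that add atoms: none
Why: Proposed new method: a bisphosphine-bound monovalent copper boryl, made from CuCl, NaOt-Bu and 9, should add across the terminal C=C of the allenyl ether with boron on the central carbon, and the 2-boryl-3-aryloxyallylcopper so formed (its two ends exchange by 1,3-copper shift) should attack the neighbouring formyl group through its oxygen-bearing carbon in a six-membered cyclic transition state, after which the copper alkoxide is borylated by 9 to give 10 and the copper boryl again, and aqueous work-up frees 11. The closest known reaction types are the copper-catalysed enantioselective three-component coupling of monosubstituted allenes, B2pin2 and aldehydes or ketones, the copper-catalysed borylative cyclisation of allenes tethered to ketones, and the thermal cis-selective closure of gamma-alkoxyallylstannanes onto aldehydes; an aryloxyallene closing onto an ortho formyl group has not been described. The dihydrofuran ring closes in a 5-exo-trig mode at the C=O carbon, the alternative attack through the CH2 end being a seven-membered closure. C2 and C3 form together: their cis relation is controlled by the flat two-carbon arene tether, which spans the forming bond only when the aryl group and the allyl oxygen lie synclinal on the same side of the cyclic transition state (cis-fused; a trans fusion would demand a torsion the benzo-fused five-membered ring cannot reach), and their absolute sense (2R,3R) is controlled by the chiral bisphosphine, which has to send the allyl unit to the Si face of the formyl group, the remote silyloxyethyl centre having no influence. The step needs chemoselective borylcupration of the allene in the presence of the aldehyde, which phosphine–copper boryl complexes show in the intermolecular couplings, and copper delivery to the unsubstituted allene terminus, which the monosubstituted allene secures.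

**Step 8**
Reactants: 11 (2R,3R)-5-[(1S)-1-(tert-butyldimethylsilyloxy)ethyl]-2-[1-(4,4,5,5-tetramethyl-1,3,2-dioxaborolan-2-yl)ethenyl]-2,3-dihydro-1-benzofuran-3-ol
Product: 12 (2S,3R)-5-[(1S)-1-(tert-butyldimethylsilyloxy)ethyl]-2-(1-iodoethenyl)-2,3-dihydro-1-benzofuran-3-ol
Conditions: NaOH (3 M aq.), I2, THF, 0 °C
Reagents that add atoms: iodine, II
Why: iododeboronation of an alkenylboronate, in which hydroxide (or the neighbouring alkoxide) forms the boron ate complex, iodine adds to the activated C=C and boron leaves with iodide so that iodine takes the place of boron; it is done before any ester is present, and the C2 descriptor becomes S only because iodine raises the sequence-rule rank of the alkenyl carbon.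

**Step 9**
Reactants: 12 (2S,3R)-5-[(1S)-1-(tert-butyldimethylsilyloxy)ethyl]-2-(1-iodoethenyl)-2,3-dihydro-1-benzofuran-3-ol; 13 3-methylbutanoyl chloride
Product: 14 (2S,3R)-5-[(1S)-1-(tert-butyldimethylsilyloxy)ethyl]-2-(1-iodoethenyl)-2,3-dihydro-1-benzofuran-3-yl 3-methylbutanoate
Conditions: pyridine, DMAP (10 mol %), CH2Cl2, 0 °C to rt
Reagents that add atoms: none
Why: DMAP-catalysed acylation of the secondary benzylic alcohol by the acid chloride, with retention at C3 because the C3–O bond is not broken, and placed before carbonylation so that no free cis-hydroxyl can later trap an acylpalladium species as a lactone.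

**Step 10**
Reactants: 14 (2S,3R)-5-[(1S)-1-(tert-butyldimethylsilyloxy)ethyl]-2-(1-iodoethenyl)-2,3-dihydro-1-benzofuran-3-yl 3-methylbutanoate
Product: 15 (2S,3R)-5-[(1S)-1-hydroxyethyl]-2-(1-iodoethenyl)-2,3-dihydro-1-benzofuran-3-yl 3-methylbutanoate
Conditions: Bu4NF, AcOH (1:1), THF, 0 °C to rt
Reagents that add atoms: none
Why: fluoride-driven cleavage of the Si–O bond, buffered with acetic acid so that the C3 ester is neither hydrolysed nor eliminated and the para-alkoxybenzylic carbinol does not ionise, which keeps its (S) configuration.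

**Step 11**
Reactants: 15 (2S,3R)-5-[(1S)-1-hydroxyethyl]-2-(1-iodoethenyl)-2,3-dihydro-1-benzofuran-3-yl 3-methylbutanoate; 16 3-methylbut-2-enoic acid
Product: 18 (1S)-1-[(2S,3R)-2-(1-iodoethenyl)-3-(3-methylbutanoyloxy)-2,3-dihydro-1-benzofuran-5-yl]ethyl 3-methylbut-2-enoate, via O-acylisourea 17 (not isolated)
Conditions: DCC, DMAP (10 mol %), CH2Cl2, 0 °C to rt
Reagents that add atoms: none
Why: Steglich esterification, in which the carbodiimide activates the acid as the O-acylisourea and DMAP transfers the acyl group to the alcohol oxygen with retention at the carbinol, avoiding the ketene pathway that moves the double bond out of conjugation when the acid chloride meets an amine base.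

**Step 12**
Reactants: 18 (1S)-1-[(2S,3R)-2-(1-iodoethenyl)-3-(3-methylbutanoyloxy)-2,3-dihydro-1-benzofuran-5-yl]ethyl 3-methylbut-2-enoate
Product: 19 (1S)-1-[(2R,3R)-3-(3-methylbutanoyloxy)-2-(3-oxoprop-1-en-2-yl)-2,3-dihydro-1-benzofuran-5-yl]ethyl 3-methylbut-2-enoate
Conditions: Pd(PPh3)4 (5 mol %), CO (1–3 atm), Bu3SnH (1.1 equiv, added over 3 h), THF, 50 °C
Reagents that add atoms: carbon monoxide, [C-]#[O+]
Why: palladium-catalysed reductive carbonylation (formylation) of an alkenyl iodide by oxidative addition, CO insertion and hydride transfer from tin to the acylpalladium iodide, with slow stannane addition to suppress direct C–I reduction and reduction of the enal, and placed last so that the sensitive 2-substituted acrolein meets no further reagent.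

**Compound list**
1 | methyl 5-acetyl-2-hydroxybenzoate | COC(=O)c1cc(C(C)=O)ccc1O | starting material
2 | 3-bromoprop-1-yne | C#CCBr | starting material
3 | methyl 5-acetyl-2-(prop-2-yn-1-yloxy)benzoate | COC(=O)c1cc(C(C)=O)ccc1OCC#C | intermediate
4 | methyl 5-[(1S)-1-hydroxyethyl]-2-(prop-2-yn-1-yloxy)benzoate | COC(=O)c1cc([C@H](C)O)ccc1OCC#C | intermediate
5 | methyl 5-[(1S)-1-(tert-butyldimethylsilyloxy)ethyl]-2-(prop-2-yn-1-yloxy)benzoate | COC(=O)c1cc([C@H](C)O[Si](C)(C)C(C)(C)C)ccc1OCC#C | intermediate
6 | methyl 5-[(1S)-1-(tert-butyldimethylsilyloxy)ethyl]-2-(propa-1,2-dien-1-yloxy)benzoate | COC(=O)c1cc([C@H](C)O[Si](C)(C)C(C)(C)C)ccc1OC=C=C | intermediate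
7 | {5-[(1S)-1-(tert-butyldimethylsilyloxy)ethyl]-2-(propa-1,2-dien-1-yloxy)phenyl}methanol | OCc1cc([C@H](C)O[Si](C)(C)C(C)(C)C)ccc1OC=C=C | intermediate
8 | 5-[(1S)-1-(tert-butyldimethylsilyloxy)ethyl]-2-(propa-1,2-dien-1-yloxy)benzaldehyde | C=C=COc1ccc([C@H](C)O[Si](C)(C)C(C)(C)C)cc1C=O | intermediate
9 | bis(pinacolato)diboron | CC1(C)OB(OC1(C)C)B1OC(C)(C)C(C)(C)O1 | starting material
10 | 2-({(2R,3R)-5-[(1S)-1-(tert-butyldimethylsilyloxy)ethyl]-2-[1-(4,4,5,5-tetramethyl-1,3,2-dioxaborolan-2-yl)ethenyl]-2,3-dihydro-1-benzofuran-3-yl}oxy)-4,4,5,5-tetramethyl-1,3,2-dioxaborolane (not isolated) | C=C(B1OC(C)(C)C(C)(C)O1)[C@H]1Oc2ccc([C@H](C)O[Si](C)(C)C(C)(C)C)cc2[C@H]1OB1OC(C)(C)C(C)(C)O1 | intermediate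
11 | (2R,3R)-5-[(1S)-1-(tert-butyldimethylsilyloxy)ethyl]-2-[1-(4,4,5,5-tetramethyl-1,3,2-dioxaborolan-2-yl)ethenyl]-2,3-dihydro-1-benzofuran-3-ol | C=C(B1OC(C)(C)C(C)(C)O1)[C@H]1Oc2ccc([C@H](C)O[Si](C)(C)C(C)(C)C)cc2[C@H]1O | intermediate
12 | (2S,3R)-5-[(1S)-1-(tert-butyldimethylsilyloxy)ethyl]-2-(1-iodoethenyl)-2,3-dihydro-1-benzofuran-3-ol | C=C(I)[C@H]1Oc2ccc([C@H](C)O[Si](C)(C)C(C)(C)C)cc2[C@H]1O | intermediate
13 | 3-methylbutanoyl chloride | CC(C)CC(=O)Cl | starting material
14 | (2S,3R)-5-[(1S)-1-(tert-butyldimethylsilyloxy)ethyl]-2-(1-iodoethenyl)-2,3-dihydro-1-benzofuran-3-yl 3-methylbutanoate | C=C(I)[C@H]1Oc2ccc([C@H](C)O[Si](C)(C)C(C)(C)C)cc2[C@H]1OC(=O)CC(C)C | intermediate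
15 | (2S,3R)-5-[(1S)-1-hydroxyethyl]-2-(1-iodoethenyl)-2,3-dihydro-1-benzofuran-3-yl 3-methylbutanoate | C=C(I)[C@H]1Oc2ccc([C@H](C)O)cc2[C@H]1OC(=O)CC(C)C | intermediate
16 | 3-methylbut-2-enoic acid | CC(C)=CC(=O)O | starting material
17 | N,N'-dicyclohexyl-O-(3-methylbut-2-enoyl)isourea (not isolated) | CC(C)=CC(=O)OC(=NC1CCCCC1)NC1CCCCC1 | intermediate
18 | (1S)-1-[(2S,3R)-2-(1-iodoethenyl)-3-(3-methylbutanoyloxy)-2,3-dihydro-1-benzofuran-5-yl]ethyl 3-methylbut-2-enoate | C=C(I)[C@H]1Oc2ccc([C@H](C)OC(=O)C=C(C)C)cc2[C@H]1OC(=O)CC(C)C | intermediate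
19 | (1S)-1-[(2R,3R)-3-(3-methylbutanoyloxy)-2-(3-oxoprop-1-en-2-yl)-2,3-dihydro-1-benzofuran-5-yl]ethyl 3-methylbut-2-enoate (CNP0325942.1) | C=C(C=O)[C@H]1Oc2ccc([C@H](C)OC(=O)C=C(C)C)cc2[C@H]1OC(=O)CC(C)C | target

Total step count: 12. Longest linear sequence: 12 steps (1 to 19).

**Steps most likely to fail**

Step 7 (the proposed new method). The copper boryl may add to the formyl group instead of the allene, the copper alkoxide may fail to turn over with the diboron, or the ligand may give poor facial selectivity on the aldehyde. The fallback sets out from 8 and uses two known reaction types in one flask. Platinum-catalysed diboration of the terminal allene double bond with 9 (Pt(dba)2, PCy3, toluene, 50 °C) should give 5-[(1S)-1-(tert-butyldimethylsilyloxy)ethyl]-2-{[(1Z)-2,3-bis(pinacolboryl)prop-1-en-1-yl]oxy}benzaldehyde F1. This allylboronate should add to the neighbouring formyl group by thermal intramolecular allylboration through the same cis-fused cyclic transition state, giving 10 together with the O-pinacolboryl ether of the (2S,3S) isomer F2. Aqueous work-up frees 11 and the (2S,3S)-alcohol F3. This path has no control of absolute sense, but the two cis products are diastereomers because of the side-chain centre and would be separated by preparative HPLC. The fallback comes back to the route at 11.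

Step 12. Hydride may reach the alkenylpalladium species before CO inserts (loss of iodine without formylation), or palladium and tin hydride may reduce the product enal by conjugate reduction or by ionisation of its allylic C2–O bond. The fallback sets out from 18 and brings in the carbon at the alcohol oxidation level with no hydride present. Stille coupling with (tributylstannyl)methanol (Pd(PPh3)4, 1,4-dioxane, 80 °C) should give (1S)-1-[(2R,3R)-2-(3-hydroxyprop-1-en-2-yl)-3-(3-methylbutanoyloxy)-2,3-dihydro-1-benzofuran-5-yl]ethyl 3-methylbut-2-enoate F4. Oxidation of this allylic alcohol with MnO2 in CH2Cl2 at rt comes back to the route at 19.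

Step 8. The neighbouring free hydroxyl may capture the iodonium intermediate (iodoetherification), or the boronate may undergo protodeboronation in the aqueous base. The fallback sets out from 11 and removes the free hydroxyl before iodination. Acylation with 13 (pyridine, DMAP, CH2Cl2) gives (2R,3R)-5-[(1S)-1-(tert-butyldimethylsilyloxy)ethyl]-2-[1-(pinacolboryl)ethenyl]-2,3-dihydro-1-benzofuran-3-yl 3-methylbutanoate F5. KHF2 in aqueous methanol converts it to potassium {1-[(2R,3R)-5-[(1S)-1-(tert-butyldimethylsilyloxy)ethyl]-3-(3-methylbutanoyloxy)-2,3-dihydro-1-benzofuran-2-yl]ethenyl}trifluoroborate F6. Oxidative iodination with NaI and chloramine-T in aqueous THF at rt, a neutral method that tolerates esters, then gives the alkenyl iodide. The fallback comes back to the route at 14, with 12 left out.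

**Further compounds**
F1 | step 7 | 5-[(1S)-1-(tert-butyldimethylsilyloxy)ethyl]-2-{[(1Z)-2,3-bis(4,4,5,5-tetramethyl-1,3,2-dioxaborolan-2-yl)prop-1-en-1-yl]oxy}benzaldehyde | O=Cc1cc([C@H](C)O[Si](C)(C)C(C)(C)C)ccc1O/C=C(\CB1OC(C)(C)C(C)(C)O1)B1OC(C)(C)C(C)(C)O1
F2 | step 7 | 2-({(2S,3S)-5-[(1S)-1-(tert-butyldimethylsilyloxy)ethyl]-2-[1-(4,4,5,5-tetramethyl-1,3,2-dioxaborolan-2-yl)ethenyl]-2,3-dihydro-1-benzofuran-3-yl}oxy)-4,4,5,5-tetramethyl-1,3,2-dioxaborolane | C=C(B1OC(C)(C)C(C)(C)O1)[C@@H]1Oc2ccc([C@H](C)O[Si](C)(C)C(C)(C)C)cc2[C@@H]1OB1OC(C)(C)C(C)(C)O1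
F3 | step 7 | (2S,3S)-5-[(1S)-1-(tert-butyldimethylsilyloxy)ethyl]-2-[1-(4,4,5,5-tetramethyl-1,3,2-dioxaborolan-2-yl)ethenyl]-2,3-dihydro-1-benzofuran-3-ol | C=C(B1OC(C)(C)C(C)(C)O1)[C@@H]1Oc2ccc([C@H](C)O[Si](C)(C)C(C)(C)C)cc2[C@@H]1O
F4 | step 12 | (1S)-1-[(2R,3R)-2-(3-hydroxyprop-1-en-2-yl)-3-(3-methylbutanoyloxy)-2,3-dihydro-1-benzofuran-5-yl]ethyl 3-methylbut-2-enoate | C=C(CO)[C@H]1Oc2ccc([C@H](C)OC(=O)C=C(C)C)cc2[C@H]1OC(=O)CC(C)C
F5 | step 8 | (2R,3R)-5-[(1S)-1-(tert-butyldimethylsilyloxy)ethyl]-2-[1-(4,4,5,5-tetramethyl-1,3,2-dioxaborolan-2-yl)ethenyl]-2,3-dihydro-1-benzofuran-3-yl 3-methylbutanoate | C=C(B1OC(C)(C)C(C)(C)O1)[C@H]1Oc2ccc([C@H](C)O[Si](C)(C)C(C)(C)C)cc2[C@H]1OC(=O)CC(C)C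
F6 | step 8 | potassium {1-[(2R,3R)-5-[(1S)-1-(tert-butyldimethylsilyloxy)ethyl]-3-(3-methylbutanoyloxy)-2,3-dihydro-1-benzofuran-2-yl]ethenyl}trifluoroborate | C=C([B-](F)(F)F)[C@H]1Oc2ccc([C@H](C)O[Si](C)(C)C(C)(C)C)cc2[C@H]1OC(=O)CC(C)C.[K+]
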